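C12–C13 is cut to release the butenolide as 3-bromofuranone. C17–O goes back to a C8=C17 methylene, a temporary C3 ketone is added and C4–C18 is cut. C9–C10 is then cut while C4–C10 is re-joined, which folds the decalin into a bicyclo[3.1.0]hexane keto ester (labdane numbering throughout).
Enabling feature: in ring A the carboxyl-bearing C4 and the methyl-bearing quaternary C10 are both bonded to C5, so C4–C5–C10 is a latent acceptor-activated cyclopropane. With the C3 ketone and the C19 ester on C4, heterolysis of C4–C10 gives an enolate at C4 and an electrophilic tertiary C10 exactly where C9 must bond to close ring B.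
Further cuts: the cyclopropane goes back to a C4 diazo carbon and the E C5=C10 alkene, C1–C2 to an acetoacetate dianion and an allylic bromide, and C8–C17 plus C9–C11 to a terminal alkyne, a silylmethyl Grignard reagent and ethylene oxide.
Forward order: the acyclic chain comes first, then the three- and five-membered rings together by carbene addition. Ring A (by enlargement) and ring B (by closure) then form in one step, and the intact butenolide ring is joined last at C12.
Stereochemistry: a chiral copper catalyst sets C5 and C10 on the cyclopropane. The key step keeps C5, inverts C10 and sets C9 through a chair and the alkene geometry from syn carbometalation. C4 comes from α-face methylation and C8 from equilibration of the C17 aldehyde.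

Key step: step 12

Assumption: the sense of induction of the copper–bis(oxazoline) catalyst in step 11 cannot be predicted with certainty, so the ligand antipode (both are commercial) that gives (1R,5R,6R)-20 is to be fixed in a trial run.

Step 1
Reactants: 1 6-methylhept-5-en-2-one
Product: 3 6-methylhept-5-en-1-yne, via enol phosphate 2 (not isolated)
Conditions: LDA (1.1 equiv), THF, −78 °C; ClP(O)(OEt)2, −78 °C to rt; LDA (2.3 equiv), −78 °C to rt
Reagents that add atoms: none
Why: Kinetic deprotonation at the methyl group, O-phosphorylation and base-induced elimination of the terminal enol phosphate is the standard conversion of a methyl ketone into a terminal alkyne, and the remote trisubstituted alkene is inert to LDA.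

Step 2
Reactants: 3 6-methylhept-5-en-1-yne
Product: 4 (2E)-2-methylhept-2-en-6-yn-1-ol
Conditions: SeO2 (0.3 equiv), t-BuOOH (2 equiv), salicylic acid (0.1 equiv), CH2Cl2, 0 °C to rt
Reagents that add atoms: tert-butyl hydroperoxide, CC(C)(C)OO (oxygen relayed by SeO2)
Why: The Riley allylic oxidation (ene reaction, then [2,3]-sigmatropic shift) attacks the electron-rich isopropylidene at the methyl group trans to the chain, which sets the E geometry of C5=C10, while the terminal alkyne reacts far more slowly.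

Step 3
Reactants: 4 (2E)-2-methylhept-2-en-6-yn-1-ol
Product: 5 tert-butyl(dimethyl){[(2E)-2-methylhept-2-en-6-yn-1-yl]oxy}silane
Conditions: TBSCl, imidazole, CH2Cl2, 0 °C to rt
Reagents that add atoms: tert-butyldimethylsilyl chloride, CC(C)(C)[Si](C)(C)Cl
Why: Imidazole-promoted silylation of a primary alcohol gives an ether that tolerates Grignard and organocopper reagents and is a poor allylic leaving group.

Step 4
Reactants: 5 tert-butyl(dimethyl){[(2E)-2-methylhept-2-en-6-yn-1-yl]oxy}silane; 6 (trimethylsilyl)methylmagnesium chloride; 7 ethylene oxide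
Product: 10 (3Z,7E)-9-[(tert-butyldimethylsilyl)oxy]-8-methyl-4-[(trimethylsilyl)methyl]nona-3,7-dien-1-ol, via silylmethylcopper 8 (not isolated), via alkenylcopper 9 (not isolated)
Conditions: 6 (1.3 equiv), CuBr·SMe2 (1.3 equiv), Et2O–Me2S, −40 °C; 5, −40 °C to rt; 1-hexynyllithium, DMPU, −78 °C; 7 (3 equiv), −78 to 0 °C
Reagents that add atoms: none
Why: In this Normant carbocupration the thermally robust silylmethylcopper adds syn with copper on the terminal carbon, so C17 and the metal on C9 are cis, and the alkenylcopper, activated as a mixed alkynyl cuprate, opens ethylene oxide with retention, which fixes the (3Z) geometry that later controls C9.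

Step 5
Reactants: 10 (3Z,7E)-9-[(tert-butyldimethylsilyl)oxy]-8-methyl-4-[(trimethylsilyl)methyl]nona-3,7-dien-1-ol
Product: 11 (3Z,7E)-9-[(tert-butyldimethylsilyl)oxy]-8-methyl-4-[(trimethylsilyl)methyl]nona-3,7-dien-1-yl pivalate
Conditions: PivCl, pyridine, DMAP (cat.), CH2Cl2, 0 °C to rt
Reagents that add atoms: pivaloyl chloride, CC(C)(C)C(=O)Cl
Why: Acylation of the primary C12 alcohol installs a hindered ester that resists the dianion of step 9 and is too weak a nucleophile to trap the cationic C8 in step 12, as an ether oxygen could.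

Step 6
Reactants: 11 (3Z,7E)-9-[(tert-butyldimethylsilyl)oxy]-8-methyl-4-[(trimethylsilyl)methyl]nona-3,7-dien-1-yl pivalate
Product: 12 (3Z,7E)-9-hydroxy-8-methyl-4-[(trimethylsilyl)methyl]nona-3,7-dien-1-yl pivalate
Conditions: TBAF, AcOH (1:1), THF, 0 °C to rt
Reagents that add atoms: none
Why: Fluoride cleavage of a primary silyl ether is fast, and buffering with acetic acid keeps the medium non-basic so that the allyltrimethylsilane and the pivalate should persist.

Step 7
Reactants: 12 (3Z,7E)-9-hydroxy-8-methyl-4-[(trimethylsilyl)methyl]nona-3,7-dien-1-yl pivalate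
Product: 13 (3Z,7E)-9-bromo-8-methyl-4-[(trimethylsilyl)methyl]nona-3,7-dien-1-yl pivalate
Conditions: CBr4, PPh3, CH2Cl2, −20 to 0 °C
Reagents that add atoms: carbon tetrabromide, BrC(Br)(Br)Br
Why: The Appel reaction converts the primary allylic alcohol by SN2 displacement under neutral conditions, so neither allylic transposition nor protodesilylation is expected.

Step 8
Reactants: 14 2,2,6-trimethyl-4H-1,3-dioxin-4-one
Product: 16 2-(trimethylsilyl)ethyl 3-oxobutanoate, via acetylketene 15 (not isolated)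
Conditions: Me3SiCH2CH2OH (1.0 equiv), toluene, 110 °C
Reagents that add atoms: 2-(trimethylsilyl)ethanol, C[Si](C)(C)CCO
Why: Thermal retro-hetero-Diels–Alder loss of acetone releases acetylketene, which the alcohol traps cleanly, and the resulting ester can be removed with fluoride at the end even from the hindered axial C19 position.

Step 9
Reactants: 13 (3Z,7E)-9-bromo-8-methyl-4-[(trimethylsilyl)methyl]nona-3,7-dien-1-yl pivalate; 16 2-(trimethylsilyl)ethyl 3-oxobutanoate
Product: 18 2-(trimethylsilyl)ethyl (6E,10Z)-6-methyl-3-oxo-13-(pivaloyloxy)-10-[(trimethylsilyl)methyl]trideca-6,10-dienoate, via acetoacetate dianion 17 (not isolated)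
Conditions: 16, NaH, THF, 0 °C; n-BuLi, 0 °C; 13, 0 °C
Reagents that add atoms: none
Why: In the γ-alkylation of an acetoacetate dianion the more basic terminal carbanion displaces the allylic bromide by SN2 and forms C1–C2, faster than any attack on the hindered pivalate.

Step 10
Reactants: 18 2-(trimethylsilyl)ethyl (6E,10Z)-6-methyl-3-oxo-13-(pivaloyloxy)-10-[(trimethylsilyl)methyl]trideca-6,10-dienoate
Product: 19 2-(trimethylsilyl)ethyl (6E,10Z)-2-diazo-6-methyl-3-oxo-13-(pivaloyloxy)-10-[(trimethylsilyl)methyl]trideca-6,10-dienoate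
Conditions: 4-acetamidobenzenesulfonyl azide, Et3N, MeCN, 0 °C to rt
Reagents that add atoms: 4-acetamidobenzenesulfonyl azide, CC(=O)Nc1ccc(cc1)S(=O)(=O)N=[N+]=[N-]
Why: Regitz diazo transfer to the activated methylene C4 of a β-keto ester runs under mild amine base that leaves the allylsilane and both esters untouched.

Step 11
Reactants: 19 2-(trimethylsilyl)ethyl (6E,10Z)-2-diazo-6-methyl-3-oxo-13-(pivaloyloxy)-10-[(trimethylsilyl)methyl]trideca-6,10-dienoate
Product: 20 2-(trimethylsilyl)ethyl (1R,5R,6R)-5-methyl-2-oxo-6-{(3Z)-6-(pivaloyloxy)-3-[(trimethylsilyl)methyl]hex-3-en-1-yl}bicyclo[3.1.0]hexane-1-carboxylate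
Conditions: Cu(MeCN)4PF6 (5 mol %), 2,2'-(propane-2,2-diyl)bis(4-tert-butyl-4,5-dihydrooxazole) (6 mol %, the enantiomer that delivers (1R,5R,6R)-20), toluene, 50 °C, slow addition of 19
Reagents that add atoms: none
Why: In this catalytic asymmetric intramolecular cyclopropanation of an α-diazo β-keto ester by a carbene of monovalent copper, the concerted syn addition carries the E geometry into the ring so that the C6 chain is exo and cis to C20 and to the ester, the ligand selects the alkene face and thereby fixes C4, C5 and C10 together, and the remote allylsilane cannot compete with closure of the five-membered ring.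

Step 12
Reactants: 20 2-(trimethylsilyl)ethyl (1R,5R,6R)-5-methyl-2-oxo-6-{(3Z)-6-(pivaloyloxy)-3-[(trimethylsilyl)methyl]hex-3-en-1-yl}bicyclo[3.1.0]hexane-1-carboxylate
Product: 22 2-(trimethylsilyl)ethyl (4aR,5S,8aR)-2-hydroxy-4a-methyl-6-methylidene-5-[2-(pivaloyloxy)ethyl]-3,4,4a,5,6,7,8,8a-octahydronaphthalene-1-carboxylate (enol form of the trans-decalin β-keto ester), via trichlorotin enolate 21 (not isolated)
Conditions: SnCl4 (2.2 equiv), 2,6-di-tert-butylpyridine (0.3 equiv), CH2Cl2, −78 to −40 °C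
Reagents that add atoms: none
Why: Proposed new method: SnCl4 held in a chelate between the C3 ketone and the C19 ester oxygen polarises the ring-fusion bond C4–C10, C9 of the allylsilane bonds to C10 from the side opposite the departing C4, the trichlorotin enolate 21 is released at C4, and the β-silyl cation at C8 loses Me3SiCl so that only the C8=C17 alkene can form. The closest known reaction types are the SnCl4-induced cyclisation of olefinic cyclopropyl ketones, the invertive Hosomi–Sakurai-type opening of donor–acceptor cyclopropanes by allylsilanes and, in geometry, the epoxide-initiated allylsilane-terminated cyclisation; new here is that a tethered allylsilane cleaves the fusion bond of a bicyclo[3.1.0]hexane keto ester. Ring B closes through a chair in a 6-endo mode (endo to the C5–C10 bond of the three-membered ring and 6-endo-trig at C8=C9), whereas ring A is not closed by a new bond but grows out of the five-membered ring when C4–C10 breaks. C5 is untouched, C10 is set by SN2-like inversion, which together with the cis relation of C20 and C6 inherited from the E alkene places C20 anti to H5 (trans-decalin), and C9 is set by the chair together with the (Z)-allylsilane geometry, which puts C11 equatorial. The step needs cleavage of C4–C10 rather than of the outer C4–C5 bond: C10 is tertiary and methyl-stabilised while C5 is secondary, the chelated ester can align with either bond, and the tether lets C9 reach C10 through a six-membered chair whereas attack at C5 would be a strained 5-endo-trig closure. The pivalate is too weakly nucleophilic to intercept C8, and the hindered pyridine removes adventitious acid that would protodesilylate the terminator.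

Step 13
Reactants: 22 2-(trimethylsilyl)ethyl (4aR,5S,8aR)-2-hydroxy-4a-methyl-6-methylidene-5-[2-(pivaloyloxy)ethyl]-3,4,4a,5,6,7,8,8a-octahydronaphthalene-1-carboxylate
Product: 23 2-(trimethylsilyl)ethyl (1R,4aR,5S,8aR)-1,4a-dimethyl-6-methylidene-2-oxo-5-[2-(pivaloyloxy)ethyl]decahydronaphthalene-1-carboxylate (4α-methyl, 4β-ester)
Conditions: MeI, K2CO3, acetone, 40 °C
Reagents that add atoms: iodomethane, CI
Why: C-alkylation of the stabilised β-keto ester enolate with a soft electrophile takes place on the α face, anti to the axial C20 methyl that screens the β face, so the new methyl (C18) becomes equatorial and the ester (C19) axial at C4.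

Step 14
Reactants: 23 2-(trimethylsilyl)ethyl (1R,4aR,5S,8aR)-1,4a-dimethyl-6-methylidene-2-oxo-5-[2-(pivaloyloxy)ethyl]decahydronaphthalene-1-carboxylate
Product: 24 2-(trimethylsilyl)ethyl (1R,2S,4aR,5S,8aR)-2-hydroxy-1,4a-dimethyl-6-methylidene-5-[2-(pivaloyloxy)ethyl]decahydronaphthalene-1-carboxylate (3β-alcohol)
Conditions: NaBH4, MeOH–THF, 0 °C to rt
Reagents that add atoms: none
Why: Borohydride reduction of the non-enolisable ketone should deliver hydride from the α face, away from the axial ester and C20, to give the equatorial 3β-alcohol, a centre that is erased two steps later.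

Step 15
Reactants: 24 2-(trimethylsilyl)ethyl (1R,2S,4aR,5S,8aR)-2-hydroxy-1,4a-dimethyl-6-methylidene-5-[2-(pivaloyloxy)ethyl]decahydronaphthalene-1-carboxylate
Product: 25 2-(trimethylsilyl)ethyl (1R,2S,4aR,5S,8aR)-2-[(1H-imidazol-1-ylcarbonothioyl)oxy]-1,4a-dimethyl-6-methylidene-5-[2-(pivaloyloxy)ethyl]decahydronaphthalene-1-carboxylate
Conditions: 1,1'-thiocarbonyldiimidazole, DMAP, toluene, 90 °C
Reagents that add atoms: 1,1'-thiocarbonyldiimidazole, S=C(n1ccnc1)n1ccnc1
Why: Thioacylation under neutral conditions (first stage of the Barton–McCombie sequence) activates the hindered alcohol without forming the free alkoxide that could start a retro-aldol cleavage of the β-hydroxy ester.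

Step 16
Reactants: 25 2-(trimethylsilyl)ethyl (1R,2S,4aR,5S,8aR)-2-[(1H-imidazol-1-ylcarbonothioyl)oxy]-1,4a-dimethyl-6-methylidene-5-[2-(pivaloyloxy)ethyl]decahydronaphthalene-1-carboxylate
Product: 26 2-(trimethylsilyl)ethyl (1S,4aR,5S,8aR)-1,4a-dimethyl-6-methylidene-5-[2-(pivaloyloxy)ethyl]decahydronaphthalene-1-carboxylate
Conditions: Bu3SnH, AIBN (cat.), toluene, 100 °C
Reagents that add atoms: none
Why: In the Barton–McCombie deoxygenation the secondary C3 radical abstracts hydrogen from the stannane and is too far from the C8=C17 alkene to cyclise onto it.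

Step 17
Reactants: 26 2-(trimethylsilyl)ethyl (1S,4aR,5S,8aR)-1,4a-dimethyl-6-methylidene-5-[2-(pivaloyloxy)ethyl]decahydronaphthalene-1-carboxylate
Product: 28 2-(trimethylsilyl)ethyl (1S,4aR,5S,6S,8aR)-6-(hydroxymethyl)-1,4a-dimethyl-5-[2-(pivaloyloxy)ethyl]decahydronaphthalene-1-carboxylate (axial 8β-CH2OH expected as the main epimer), via borane adduct 27 (not isolated)
Conditions: 9-BBN, THF, 60 °C; H2O2, NaOH, H2O, 0 °C to rt
Reagents that add atoms: hydrogen peroxide, OO
Why: Anti-Markovnikov hydroboration–oxidation places oxygen on C17 without touching the esters, and the bulky borane should approach the α face away from the axial C20, which leaves C17 provisionally axial, an outcome corrected in step 19.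

Step 18
Reactants: 28 2-(trimethylsilyl)ethyl (1S,4aR,5S,6S,8aR)-6-(hydroxymethyl)-1,4a-dimethyl-5-[2-(pivaloyloxy)ethyl]decahydronaphthalene-1-carboxylate
Product: 29 2-(trimethylsilyl)ethyl (1S,4aR,5S,6S,8aR)-6-formyl-1,4a-dimethyl-5-[2-(pivaloyloxy)ethyl]decahydronaphthalene-1-carboxylate (axial aldehyde)
Conditions: Dess–Martin periodinane, CH2Cl2, 0 °C to rt
Reagents that add atoms: none
Why: Dess–Martin oxidation takes the primary alcohol to the aldehyde under near-neutral conditions without over-oxidation.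

Step 19
Reactants: 29 2-(trimethylsilyl)ethyl (1S,4aR,5S,6S,8aR)-6-formyl-1,4a-dimethyl-5-[2-(pivaloyloxy)ethyl]decahydronaphthalene-1-carboxylate
Product: 31 2-(trimethylsilyl)ethyl (1S,4aR,5S,6R,8aR)-6-(hydroxymethyl)-1,4a-dimethyl-5-[2-(pivaloyloxy)ethyl]decahydronaphthalene-1-carboxylate (equatorial 8α-CH2OH), via equatorial aldehyde 30 (not isolated)
Conditions: K2CO3 (0.5 equiv), MeOH, rt; NaBH4, 0 °C
Reagents that add atoms: none
Why: Base-mediated enolisation equilibrates C8 to the equatorial aldehyde, which escapes the 1,3-diaxial contact with C20 and lies trans-diequatorial to the C9 chain so that both hydroboration epimers converge, and borohydride reduction in the same flask then locks this configuration.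

Step 20
Reactants: 31 2-(trimethylsilyl)ethyl (1S,4aR,5S,6R,8aR)-6-(hydroxymethyl)-1,4a-dimethyl-5-[2-(pivaloyloxy)ethyl]decahydronaphthalene-1-carboxylate
Product: 32 2-(trimethylsilyl)ethyl (1S,4aR,5S,6R,8aR)-6-{[(tert-butyldimethylsilyl)oxy]methyl}-1,4a-dimethyl-5-[2-(pivaloyloxy)ethyl]decahydronaphthalene-1-carboxylate
Conditions: TBSCl, imidazole, DMF, rt
Reagents that add atoms: tert-butyldimethylsilyl chloride, CC(C)(C)[Si](C)(C)Cl
Why: Standard silylation masks C17–OH with a group that falls together with the ester in the final fluoride step.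

Step 21
Reactants: 32 2-(trimethylsilyl)ethyl (1S,4aR,5S,6R,8aR)-6-{[(tert-butyldimethylsilyl)oxy]methyl}-1,4a-dimethyl-5-[2-(pivaloyloxy)ethyl]decahydronaphthalene-1-carboxylate
Product: 33 2-(trimethylsilyl)ethyl (1S,4aR,5S,6R,8aR)-6-{[(tert-butyldimethylsilyl)oxy]methyl}-5-(2-hydroxyethyl)-1,4a-dimethyldecahydronaphthalene-1-carboxylate
Conditions: DIBAL-H (2.2 equiv), CH2Cl2, −78 °C
Reagents that add atoms: none
Why: Reductive cleavage of the pivalate of a primary alcohol is fast at low temperature, whereas the axial C19 ester on a quaternary carbon, pressed against C20, is markedly more hindered and should survive.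

Step 22
Reactants: 33 2-(trimethylsilyl)ethyl (1S,4aR,5S,6R,8aR)-6-{[(tert-butyldimethylsilyl)oxy]methyl}-5-(2-hydroxyethyl)-1,4a-dimethyldecahydronaphthalene-1-carboxylate
Product: 34 2-(trimethylsilyl)ethyl (1S,4aR,5S,6R,8aR)-6-{[(tert-butyldimethylsilyl)oxy]methyl}-5-(2-iodoethyl)-1,4a-dimethyldecahydronaphthalene-1-carboxylate
Conditions: I2, PPh3, imidazole, CH2Cl2, 0 °C to rt
Reagents that add atoms: iodine, II
Why: The Garegg–Samuelsson (Appel-type) iodination converts the unhindered primary C12 alcohol by SN2 displacement under conditions that spare the silyl ether and the ester.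

Step 23
Reactants: 34 2-(trimethylsilyl)ethyl (1S,4aR,5S,6R,8aR)-6-{[(tert-butyldimethylsilyl)oxy]methyl}-5-(2-iodoethyl)-1,4a-dimethyldecahydronaphthalene-1-carboxylate; 35 3-bromofuran-2(5H)-one
Product: 37 2-(trimethylsilyl)ethyl (1S,4aR,5S,6R,8aR)-6-{[(tert-butyldimethylsilyl)oxy]methyl}-1,4a-dimethyl-5-[2-(2-oxo-2,5-dihydrofuran-3-yl)ethyl]decahydronaphthalene-1-carboxylate, via alkylzinc iodide 36 (not isolated)
Conditions: Zn dust, LiCl, THF, 40 °C; 35 (1.2 equiv), Pd(OAc)2 (3 mol %), SPhos (6 mol %), THF, rt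
Reagents that add atoms: none
Why: LiCl-assisted zinc insertion gives an ester-tolerant alkylzinc iodide for an sp3–sp2 Negishi coupling, in which zerovalent palladium adds quickly to the C–Br bond of the electron-poor bromobutenolide and the bulky biaryl phosphine favours reductive elimination over β-hydride elimination, forming C12–C13 without touching a stereocentre.

Step 24
Reactants: 37 2-(trimethylsilyl)ethyl (1S,4aR,5S,6R,8aR)-6-{[(tert-butyldimethylsilyl)oxy]methyl}-1,4a-dimethyl-5-[2-(2-oxo-2,5-dihydrofuran-3-yl)ethyl]decahydronaphthalene-1-carboxylate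
Product: 38 (1S,4aR,5S,6R,8aR)-6-(hydroxymethyl)-1,4a-dimethyl-5-[2-(2-oxo-2,5-dihydrofuran-3-yl)ethyl]decahydronaphthalene-1-carboxylic acid (CNP0562063.1)
Conditions: TBAF, AcOH (1:1), THF, rt to 40 °C
Reagents that add atoms: none
Why: Fluoride attacks silicon, remote from the hindered carbonyl, so the 2-(trimethylsilyl)ethyl ester fragments (Peterson-type β-elimination) and the silyl ether is cleaved in one operation, while the acetic acid buffer protects the base-sensitive butenolide.

Compound list
1 | 6-methylhept-5-en-2-one | CC(=O)CCC=C(C)C | starting material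
2 | diethyl 6-methylhepta-1,5-dien-2-yl phosphate | C=C(CCC=C(C)C)OP(=O)(OCC)OCC | intermediate
3 | 6-methylhept-5-en-1-yne | C#CCCC=C(C)C | intermediate
4 | (2E)-2-methylhept-2-en-6-yn-1-ol | C#CCC/C=C(\C)CO | intermediate
5 | tert-butyl(dimethyl){[(2E)-2-methylhept-2-en-6-yn-1-yl]oxy}silane | C#CCC/C=C(\C)CO[Si](C)(C)C(C)(C)C | intermediate
6 | (trimethylsilyl)methylmagnesium chloride | C[Si](C)(C)C[Mg]Cl | starting material
7 | ethylene oxide | C1CO1 | starting material
8 | [(trimethylsilyl)methyl]copper | C[Si](C)(C)C[Cu] | intermediate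
9 | (1Z,5E)-7-[(tert-butyldimethylsilyl)oxy]-6-methyl-2-[(trimethylsilyl)methyl]hepta-1,5-dien-1-ylcopper | [Cu]/C=C(\C[Si](C)(C)C)CC/C=C(\C)CO[Si](C)(C)C(C)(C)C | intermediate
10 | (3Z,7E)-9-[(tert-butyldimethylsilyl)oxy]-8-methyl-4-[(trimethylsilyl)methyl]nona-3,7-dien-1-ol | OCC/C=C(\C[Si](C)(C)C)CC/C=C(\C)CO[Si](C)(C)C(C)(C)C | intermediate
11 | (3Z,7E)-9-[(tert-butyldimethylsilyl)oxy]-8-methyl-4-[(trimethylsilyl)methyl]nona-3,7-dien-1-yl pivalate | CC(C)(C)C(=O)OCC/C=C(\C[Si](C)(C)C)CC/C=C(\C)CO[Si](C)(C)C(C)(C)C | intermediate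
12 | (3Z,7E)-9-hydroxy-8-methyl-4-[(trimethylsilyl)methyl]nona-3,7-dien-1-yl pivalate | CC(C)(C)C(=O)OCC/C=C(\C[Si](C)(C)C)CC/C=C(\C)CO | intermediate
13 | (3Z,7E)-9-bromo-8-methyl-4-[(trimethylsilyl)methyl]nona-3,7-dien-1-yl pivalate | CC(C)(C)C(=O)OCC/C=C(\C[Si](C)(C)C)CC/C=C(\C)CBr | intermediate
14 | 2,2,6-trimethyl-4H-1,3-dioxin-4-one | CC1=CC(=O)OC(C)(C)O1 | starting material
15 | acetylketene (3-oxobut-1-en-1-one) | CC(=O)C=C=O | intermediate
16 | 2-(trimethylsilyl)ethyl 3-oxobutanoate | CC(=O)CC(=O)OCC[Si](C)(C)C | intermediate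
17 | lithium sodium C2,C4-dianion of 16 | [Li+].[Na+].[CH2-]C(=O)[CH-]C(=O)OCC[Si](C)(C)C | intermediate
18 | 2-(trimethylsilyl)ethyl (6E,10Z)-6-methyl-3-oxo-13-(pivaloyloxy)-10-[(trimethylsilyl)methyl]trideca-6,10-dienoate | CC(C)(C)C(=O)OCC/C=C(\C[Si](C)(C)C)CC/C=C(\C)CCC(=O)CC(=O)OCC[Si](C)(C)C | intermediate
19 | 2-(trimethylsilyl)ethyl (6E,10Z)-2-diazo-6-methyl-3-oxo-13-(pivaloyloxy)-10-[(trimethylsilyl)methyl]trideca-6,10-dienoate | CC(C)(C)C(=O)OCC/C=C(\C[Si](C)(C)C)CC/C=C(\C)CCC(=O)C(=[N+]=[N-])C(=O)OCC[Si](C)(C)C | intermediate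
20 | 2-(trimethylsilyl)ethyl (1R,5R,6R)-5-methyl-2-oxo-6-{(3Z)-6-(pivaloyloxy)-3-[(trimethylsilyl)methyl]hex-3-en-1-yl}bicyclo[3.1.0]hexane-1-carboxylate | C[Si](C)(C)CCOC(=O)[C@@]12C(=O)CC[C@]1(C)[C@H]2CC/C(C[Si](C)(C)C)=C/CCOC(=O)C(C)(C)C | intermediate
21 | trichlorotin enolate of 22 (tin on the C3 oxygen) | C[C@]12CCC(O[Sn](Cl)(Cl)Cl)=C(C(=O)OCC[Si](C)(C)C)[C@@H]1CCC(=C)[C@@H]2CCOC(=O)C(C)(C)C | intermediate
22 | 2-(trimethylsilyl)ethyl (4aR,5S,8aR)-2-hydroxy-4a-methyl-6-methylidene-5-[2-(pivaloyloxy)ethyl]-3,4,4a,5,6,7,8,8a-octahydronaphthalene-1-carboxylate (enol form) | C[C@]12CCC(O)=C(C(=O)OCC[Si](C)(C)C)[C@@H]1CCC(=C)[C@@H]2CCOC(=O)C(C)(C)C | intermediate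
23 | 2-(trimethylsilyl)ethyl (1R,4aR,5S,8aR)-1,4a-dimethyl-6-methylidene-2-oxo-5-[2-(pivaloyloxy)ethyl]decahydronaphthalene-1-carboxylate | C[C@]12CCC(=O)[C@](C)(C(=O)OCC[Si](C)(C)C)[C@@H]1CCC(=C)[C@@H]2CCOC(=O)C(C)(C)C | intermediate
24 | 2-(trimethylsilyl)ethyl (1R,2S,4aR,5S,8aR)-2-hydroxy-1,4a-dimethyl-6-methylidene-5-[2-(pivaloyloxy)ethyl]decahydronaphthalene-1-carboxylate | C[C@]12CC[C@H](O)[C@](C)(C(=O)OCC[Si](C)(C)C)[C@@H]1CCC(=C)[C@@H]2CCOC(=O)C(C)(C)C | intermediate
25 | 2-(trimethylsilyl)ethyl (1R,2S,4aR,5S,8aR)-2-[(1H-imidazol-1-ylcarbonothioyl)oxy]-1,4a-dimethyl-6-methylidene-5-[2-(pivaloyloxy)ethyl]decahydronaphthalene-1-carboxylate | C[C@]12CC[C@H](OC(=S)n3ccnc3)[C@](C)(C(=O)OCC[Si](C)(C)C)[C@@H]1CCC(=C)[C@@H]2CCOC(=O)C(C)(C)C | intermediate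
26 | 2-(trimethylsilyl)ethyl (1S,4aR,5S,8aR)-1,4a-dimethyl-6-methylidene-5-[2-(pivaloyloxy)ethyl]decahydronaphthalene-1-carboxylate | C[C@]12CCC[C@](C)(C(=O)OCC[Si](C)(C)C)[C@@H]1CCC(=C)[C@@H]2CCOC(=O)C(C)(C)C | intermediate
27 | 9-BBN adduct of 26 (boron on C17, C17 axial and β, H8 α) | C[C@]12CCC[C@](C)(C(=O)OCC[Si](C)(C)C)[C@@H]1CC[C@H](CB3C4CCCC3CCC4)[C@@H]2CCOC(=O)C(C)(C)C | intermediate
28 | 2-(trimethylsilyl)ethyl (1S,4aR,5S,6S,8aR)-6-(hydroxymethyl)-1,4a-dimethyl-5-[2-(pivaloyloxy)ethyl]decahydronaphthalene-1-carboxylate | C[C@]12CCC[C@](C)(C(=O)OCC[Si](C)(C)C)[C@@H]1CC[C@H](CO)[C@@H]2CCOC(=O)C(C)(C)C | intermediate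
29 | 2-(trimethylsilyl)ethyl (1S,4aR,5S,6S,8aR)-6-formyl-1,4a-dimethyl-5-[2-(pivaloyloxy)ethyl]decahydronaphthalene-1-carboxylate | C[C@]12CCC[C@](C)(C(=O)OCC[Si](C)(C)C)[C@@H]1CC[C@H](C=O)[C@@H]2CCOC(=O)C(C)(C)C | intermediate
30 | 2-(trimethylsilyl)ethyl (1S,4aR,5S,6R,8aR)-6-formyl-1,4a-dimethyl-5-[2-(pivaloyloxy)ethyl]decahydronaphthalene-1-carboxylate | C[C@]12CCC[C@](C)(C(=O)OCC[Si](C)(C)C)[C@@H]1CC[C@@H](C=O)[C@@H]2CCOC(=O)C(C)(C)C | intermediate
31 | 2-(trimethylsilyl)ethyl (1S,4aR,5S,6R,8aR)-6-(hydroxymethyl)-1,4a-dimethyl-5-[2-(pivaloyloxy)ethyl]decahydronaphthalene-1-carboxylate | C[C@]12CCC[C@](C)(C(=O)OCC[Si](C)(C)C)[C@@H]1CC[C@@H](CO)[C@@H]2CCOC(=O)C(C)(C)C | intermediate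
32 | 2-(trimethylsilyl)ethyl (1S,4aR,5S,6R,8aR)-6-{[(tert-butyldimethylsilyl)oxy]methyl}-1,4a-dimethyl-5-[2-(pivaloyloxy)ethyl]decahydronaphthalene-1-carboxylate | C[C@]12CCC[C@](C)(C(=O)OCC[Si](C)(C)C)[C@@H]1CC[C@@H](CO[Si](C)(C)C(C)(C)C)[C@@H]2CCOC(=O)C(C)(C)C | intermediate
33 | 2-(trimethylsilyl)ethyl (1S,4aR,5S,6R,8aR)-6-{[(tert-butyldimethylsilyl)oxy]methyl}-5-(2-hydroxyethyl)-1,4a-dimethyldecahydronaphthalene-1-carboxylate | C[C@]12CCC[C@](C)(C(=O)OCC[Si](C)(C)C)[C@@H]1CC[C@@H](CO[Si](C)(C)C(C)(C)C)[C@@H]2CCO | intermediate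
34 | 2-(trimethylsilyl)ethyl (1S,4aR,5S,6R,8aR)-6-{[(tert-butyldimethylsilyl)oxy]methyl}-5-(2-iodoethyl)-1,4a-dimethyldecahydronaphthalene-1-carboxylate | C[C@]12CCC[C@](C)(C(=O)OCC[Si](C)(C)C)[C@@H]1CC[C@@H](CO[Si](C)(C)C(C)(C)C)[C@@H]2CCI | intermediate
35 | 3-bromofuran-2(5H)-one | O=C1OCC=C1Br | starting material
36 | alkylzinc iodide from 34 (zinc on C12) | C[C@]12CCC[C@](C)(C(=O)OCC[Si](C)(C)C)[C@@H]1CC[C@@H](CO[Si](C)(C)C(C)(C)C)[C@@H]2CC[Zn]I | intermediate
37 | 2-(trimethylsilyl)ethyl (1S,4aR,5S,6R,8aR)-6-{[(tert-butyldimethylsilyl)oxy]methyl}-1,4a-dimethyl-5-[2-(2-oxo-2,5-dihydrofuran-3-yl)ethyl]decahydronaphthalene-1-carboxylate | C[C@]12CCC[C@](C)(C(=O)OCC[Si](C)(C)C)[C@@H]1CC[C@@H](CO[Si](C)(C)C(C)(C)C)[C@@H]2CCC1=CCOC1=O | intermediate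
38 | (1S,4aR,5S,6R,8aR)-6-(hydroxymethyl)-1,4a-dimethyl-5-[2-(2-oxo-2,5-dihydrofuran-3-yl)ethyl]decahydronaphthalene-1-carboxylic acid (17-hydroxy-8βH-labd-13-en-16,15-olid-19-oic acid) | C[C@]12CCC[C@](C)(C(=O)O)[C@@H]1CC[C@@H](CO)[C@@H]2CCC1=CCOC1=O | target

Total step count: 24.
Longest linear sequence: 23 steps (steps 1–7 and 9–24, from 1); step 8 is the one-step side branch.

Steps most likely to fail

Step 12 (key step). What may go wrong:
- heterolysis of the outer C4–C5 bond, which overlaps better with the ring ketone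
- full ionisation at C10 followed by proton loss, or by capture without stereochemical memory
- protodesilylation or tin exchange of the allylsilane before it can attack

Fallback, setting out from 13 and 14 and coming back at 22. Dioxinone 14 would be heated with (+)-8-phenylmenthol to give (1S,2R,5S)-8-phenylmenthyl acetoacetate F1. Its dianion (NaH, then n-BuLi) would be alkylated with bromide 13 to give the acyclic 8-phenylmenthyl keto ester F2. Mn(OAc)3·2H2O with Yb(OTf)3 in CF3CH2OH at 0 °C would then start the known oxidative radical bicyclisation of β-keto esters by trivalent manganese. The C4 radical closes 6-endo onto C5 and the C10 radical closes 6-endo onto C9. The β-silyl radical at C8 is oxidised and desilylated, as in oxidative allylations of 1,3-dicarbonyl compounds with allylsilanes, to give the 8-phenylmenthyl decalin keto ester F3. The (+)-auxiliary is taken by analogy with its known bias toward the 5α,10β series, and its antipode would be used if the sense proved opposite. DMAP-catalysed transesterification through the acylketene with excess 2-(trimethylsilyl)ethanol in hot toluene would return 22.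

Step 11. What may go wrong: poor facial selectivity of the reactive acceptor/acceptor copper carbene toward the trisubstituted alkene, and slow decomposition of the stabilised diazo compound.

Fallback, setting out from 24 and coming back at 24. The cyclopropanation would be run for throughput only (for example with achiral Rh2(OAc)4), and material of low enantiomeric purity would be taken through steps 12–14. Alcohol 24 would be esterified with (S)-O-methylmandelic acid (DCC, DMAP, CH2Cl2) to give the (S)-O-methylmandelate of 24 F4. The diastereomer derived from the wanted enantiomer would be separated by chromatography or crystallisation. Methanolysis of the activated α-alkoxy ester (K2CO3, MeOH, rt), which should spare the pivalate and the hindered C19 ester, would return 24 as a single enantiomer.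

Step 4. What may go wrong: slow transfer of the silylmethyl group from copper to the alkyne, competing metalation of the terminal alkyne, and sluggish opening of the epoxide by the alkenylcopper.

Fallback, setting out from 5 (with 7 and 6) and coming back at 10. The lithium acetylide of 5 (n-BuLi, THF, −78 °C) would open ethylene oxide 7 in the presence of BF3·OEt2 to give the homopropargylic alcohol (7E)-9-[(tert-butyldimethylsilyl)oxy]-8-methylnon-7-en-3-yn-1-ol F5. A 5-endo-dig cycloisomerisation (PdCl2(PhCN)2, Et2O, rt) would give the 5-substituted 2,3-dihydrofuran F6. A Kumada-type coupling of the cyclic enol ether C–O bond with Grignard reagent 6, catalysed by zerovalent nickel generated from NiCl2(PPh3)2 in hot toluene, would open the ring with retention. The ring holds oxygen, and hence the incoming CH2SiMe3 group, cis to C11, which gives 10 with the same (3Z) geometry. The allylic silyl ether is the group to watch under these conditions.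

Further compounds
F1 | step 12 | (1S,2R,5S)-5-methyl-2-(2-phenylpropan-2-yl)cyclohexyl 3-oxobutanoate | CC(=O)CC(=O)O[C@H]1C[C@@H](C)CC[C@@H]1C(C)(C)c1ccccc1
F2 | step 12 | (1S,2R,5S)-5-methyl-2-(2-phenylpropan-2-yl)cyclohexyl (6E,10Z)-6-methyl-3-oxo-13-(pivaloyloxy)-10-[(trimethylsilyl)methyl]trideca-6,10-dienoate | CC(C)(C)C(=O)OCC/C=C(\C[Si](C)(C)C)CC/C=C(\C)CCC(=O)CC(=O)O[C@H]1C[C@@H](C)CC[C@@H]1C(C)(C)c1ccccc1
F3 | step 12 | (1S,2R,5S)-5-methyl-2-(2-phenylpropan-2-yl)cyclohexyl (4aR,5S,8aR)-2-hydroxy-4a-methyl-6-methylidene-5-[2-(pivaloyloxy)ethyl]-3,4,4a,5,6,7,8,8a-octahydronaphthalene-1-carboxylate (enol form) | C[C@]12CCC(O)=C(C(=O)O[C@H]3C[C@@H](C)CC[C@@H]3C(C)(C)c3ccccc3)[C@@H]1CCC(=C)[C@@H]2CCOC(=O)C(C)(C)C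
F4 | step 11 | 2-(trimethylsilyl)ethyl (1R,2S,4aR,5S,8aR)-2-{[(2S)-2-methoxy-2-phenylacetyl]oxy}-1,4a-dimethyl-6-methylidene-5-[2-(pivaloyloxy)ethyl]decahydronaphthalene-1-carboxylate | C[C@]12CC[C@H](OC(=O)[C@@H](OC)c3ccccc3)[C@](C)(C(=O)OCC[Si](C)(C)C)[C@@H]1CCC(=C)[C@@H]2CCOC(=O)C(C)(C)C
F5 | step 4 | (7E)-9-[(tert-butyldimethylsilyl)oxy]-8-methylnon-7-en-3-yn-1-ol | OCCC#CCC/C=C(\C)CO[Si](C)(C)C(C)(C)C
F6 | step 4 | tert-butyl{[(2E)-5-(4,5-dihydrofuran-2-yl)-2-methylpent-2-en-1-yl]oxy}dimethylsilane | CC(C)(C)[Si](C)(C)OC/C(C)=C/CCC1=CCCO1
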